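**Retrosynthetic overview**

1. The strategy rests on the pyrrole ring (N1, C2, C3, C4, C5) of the achiral target 5-henicosyl-1H-pyrrole-2-carbaldehyde. N1, C2 and the formyl carbon are the N, Cα and CH2O of L-serine; C3 is the former serine carboxyl carbon (the CHO of Garner aldehyde); C4, C5 and the C21 chain are 1-tricosyne.
2. Endgame: target ⇐ N-Boc removal ⇐ MnO2 oxidation of the 2-hydroxymethyl group ⇐ desilylation of the N-Boc 2-(silyloxymethyl)-5-henicosylpyrrole.
3. Key disconnection N1–C5: the only ring, the pyrrole, is closed by gold-catalysed 5-endo-dig hydroamination of an N-Boc 1-amino-3-alkyn-2-ol, followed by loss of water across C2–C3.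
4. The alkynol ⇐ primary O-silylation and acetonide methanolysis ⇐ C3–C4 bond formation by addition of lithium tricosynide to (S)-Garner aldehyde.
5. 1-Tricosyne ⇐ Ohira–Bestmann homologation of docosanal ⇐ 1-docosanol.

Key step: step 6

Assumption: the acetylide addition is taken to favour the anti (Felkin–Anh) carbinol, which is the epimer drawn for the adduct and the later sp3 intermediates. The minor epimer is carried along unseparated, because both stereocentres vanish when the pyrrole forms.

**Route**

Step 1
Reactants: 1 1-docosanol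
Product: 2 docosanal
Conditions: TEMPO (10 mol %), PhI(OAc)2 (1.1 equiv), CH2Cl2, 30 °C
Reagents that add atoms: none
Why: TEMPO-catalysed oxidation with PhI(OAc)2 as terminal oxidant should stop at the aldehyde for a primary aliphatic alcohol and tolerates the warm, dilute CH2Cl2 needed to keep the waxy substrate dissolved.

Step 2
Reactants: 2 docosanal; 3 dimethyl (1-diazo-2-oxopropyl)phosphonate
Product: 5 1-tricosyne, via 1-diazotricos-1-ene 4 (not isolated)
Conditions: K2CO3 (2 equiv), MeOH/THF (1:1), rt
Reagents that add atoms: dimethyl (1-diazo-2-oxopropyl)phosphonate (3), COP(=O)(OC)C(=[N+]=[N-])C(C)=O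
Why: Ohira–Bestmann homologation: methanolysis of the acetyl group releases the dimethyl diazomethylphosphonate anion, which olefinates the aldehyde to diazoalkene 4, and loss of N2 with 1,2-hydrogen shift of the alkylidene carbene gives the terminal alkyne under base mild enough to spare the enolisable aldehyde.

Step 3
Reactants: 5 1-tricosyne; 6 (S)-Garner aldehyde (tert-butyl (4S)-4-formyl-2,2-dimethyl-1,3-oxazolidine-3-carboxylate)
Product: 8 tert-butyl (4S)-4-[(1R)-1-hydroxytetracos-2-yn-1-yl]-2,2-dimethyl-1,3-oxazolidine-3-carboxylate, via lithium tricos-1-yn-1-ide 7 (not isolated)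
Conditions: n-BuLi (1.0 equiv), THF, −20 °C; then 6 (0.9 equiv), −78 → −20 °C; sat. aq NH4Cl
Reagents that add atoms: none
Why: 1,2-addition of a lithium acetylide to an α-amino aldehyde forms the C3–C4 bond of the future pyrrole; Felkin–Anh attack should favour the anti (1R) carbinol, but the epimer ratio does not matter because this centre and C4 of the oxazolidine both become sp2 in step 6.

Step 4
Reactants: 8 tert-butyl (4S)-4-[(1R)-1-hydroxytetracos-2-yn-1-yl]-2,2-dimethyl-1,3-oxazolidine-3-carboxylate
Product: 9 tert-butyl N-[(2S,3R)-1,3-dihydroxyhexacos-4-yn-2-yl]carbamate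
Conditions: p-TsOH·H2O (10 mol %), MeOH/THF (3:1), rt
Reagents that add atoms: none
Why: Acid-catalysed transketalisation of the N,O-isopropylidene group with methanol frees the primary hydroxyl and the carbamate N–H, while the Boc group and the propargylic alcohol should survive catalytic sulfonic acid at room temperature.

Step 5
Reactants: 9 tert-butyl N-[(2S,3R)-1,3-dihydroxyhexacos-4-yn-2-yl]carbamate
Product: 10 tert-butyl N-[(2S,3R)-1-{[tert-butyl(dimethyl)silyl]oxy}-3-hydroxyhexacos-4-yn-2-yl]carbamate
Conditions: TBSCl (1.05 equiv), imidazole (2 equiv), CH2Cl2, 0 °C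
Reagents that add atoms: tert-butyldimethylsilyl chloride (TBSCl), CC(C)(C)[Si](C)(C)Cl
Why: Selective silylation: the unhindered primary hydroxyl should react with TBSCl/imidazole far faster than the secondary propargylic hydroxyl at 0 °C with only a slight excess of reagent.

Step 6
Reactants: 10 tert-butyl N-[(2S,3R)-1-{[tert-butyl(dimethyl)silyl]oxy}-3-hydroxyhexacos-4-yn-2-yl]carbamate
Product: 12 tert-butyl 2-{[tert-butyl(dimethyl)silyl]oxymethyl}-5-henicosyl-1H-pyrrole-1-carboxylate, via 3-hydroxy-2,3-dihydropyrrole carbamate 11 (not isolated)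
Conditions: Ph3PAuCl (2 mol %), AgOTf (2 mol %), toluene, rt
Reagents that add atoms: none
Why: Chloride abstraction by AgOTf gives cationic Ph3PAu+ (monovalent gold), which π-activates the C4≡C5 triple bond; the carbamate nitrogen adds anti to gold at the distal alkyne carbon C5, forming N1–C5, and protodeauration of the vinylgold gives hydroxy-dihydropyrrole 11. Ionisation of the allylic C3 hydroxyl (the cation is stabilised through the N1–C5=C4 enamide) and loss of the C2 proton then expel water and aromatise the ring. The closest known reaction type is the gold- or silver-catalysed dehydrative cycloisomerisation of N-protected 1-amino-3-alkyn-2-ols to pyrroles. The single ring closes in the 5-endo-dig mode. No stereocentre is created and the two in 10 are destroyed, so both carbinol epimers converge on 12. The step needs nitrogen rather than oxygen attack and C5 rather than C4 regiochemistry: the primary oxygen is capped as its TBS ether, the secondary hydroxyl could only close a three- or four-membered ring, nitrogen attack at C4 would be a 4-exo closure, and the internal alkyne should resist the alternative 6-exo attack by the carbamate carbonyl oxygen.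

Step 7
Reactants: 12 tert-butyl 2-{[tert-butyl(dimethyl)silyl]oxymethyl}-5-henicosyl-1H-pyrrole-1-carboxylate
Product: 13 tert-butyl 5-henicosyl-2-(hydroxymethyl)-1H-pyrrole-1-carboxylate
Conditions: TBAF (1.5 equiv), AcOH (1.5 equiv), THF, 0 °C → rt
Reagents that add atoms: none
Why: Fluoride-mediated cleavage of the Si–O bond; buffering TBAF with acetic acid keeps the liberated alkoxide protonated so that it should not attack the neighbouring N-Boc carbonyl.

Step 8
Reactants: 13 tert-butyl 5-henicosyl-2-(hydroxymethyl)-1H-pyrrole-1-carboxylate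
Product: 14 tert-butyl 2-formyl-5-henicosyl-1H-pyrrole-1-carboxylate
Conditions: activated MnO2 (15 equiv), CH2Cl2, rt
Reagents that add atoms: none
Why: MnO2 oxidation of a heteroaryl (benzylic-type) carbinol should stop at the aldehyde, and the N-Boc group keeps the pyrrole electron-poor enough to resist oxidative degradation.

Step 9
Reactants: 14 tert-butyl 2-formyl-5-henicosyl-1H-pyrrole-1-carboxylate
Product: 15 5-henicosyl-1H-pyrrole-2-carbaldehyde
Conditions: K2CO3 (0.3 equiv), MeOH/THF (2:1), rt
Reagents that add atoms: none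
Why: Base-catalysed methanolysis of an N-acyl pyrrole: the 2-formylpyrrolide is a good leaving group, so methoxide should transfer the Boc group to methanol without acid that could degrade the pyrrole aldehyde.

**Compound list**

1 | 1-docosanol | CCCCCCCCCCCCCCCCCCCCCCO | starting material
2 | docosanal | CCCCCCCCCCCCCCCCCCCCCC=O | intermediate
3 | dimethyl (1-diazo-2-oxopropyl)phosphonate | COP(=O)(OC)C(=[N+]=[N-])C(C)=O | starting material
4 | 1-diazotricos-1-ene | CCCCCCCCCCCCCCCCCCCCCC=C=[N+]=[N-] | intermediate (not isolated)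
5 | 1-tricosyne | CCCCCCCCCCCCCCCCCCCCCC#C | intermediate
6 | (S)-Garner aldehyde, tert-butyl (4S)-4-formyl-2,2-dimethyl-1,3-oxazolidine-3-carboxylate | CC1(C)OC[C@@H](C=O)N1C(=O)OC(C)(C)C | starting material
7 | lithium tricos-1-yn-1-ide | CCCCCCCCCCCCCCCCCCCCCC#C[Li] | intermediate (not isolated)
8 | tert-butyl (4S)-4-[(1R)-1-hydroxytetracos-2-yn-1-yl]-2,2-dimethyl-1,3-oxazolidine-3-carboxylate (anti epimer drawn) | CCCCCCCCCCCCCCCCCCCCCC#C[C@@H](O)[C@@H]1COC(C)(C)N1C(=O)OC(C)(C)C | intermediate
9 | tert-butyl N-[(2S,3R)-1,3-dihydroxyhexacos-4-yn-2-yl]carbamate | CCCCCCCCCCCCCCCCCCCCCC#C[C@@H](O)[C@H](CO)NC(=O)OC(C)(C)C | intermediate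
10 | tert-butyl N-[(2S,3R)-1-{[tert-butyl(dimethyl)silyl]oxy}-3-hydroxyhexacos-4-yn-2-yl]carbamate | CCCCCCCCCCCCCCCCCCCCCC#C[C@@H](O)[C@H](CO[Si](C)(C)C(C)(C)C)NC(=O)OC(C)(C)C | intermediate
11 | tert-butyl (2S,3R)-2-{[tert-butyl(dimethyl)silyl]oxymethyl}-5-henicosyl-3-hydroxy-2,3-dihydro-1H-pyrrole-1-carboxylate | CCCCCCCCCCCCCCCCCCCCCC1=C[C@@H](O)[C@H](CO[Si](C)(C)C(C)(C)C)N1C(=O)OC(C)(C)C | intermediate (not isolated)
12 | tert-butyl 2-{[tert-butyl(dimethyl)silyl]oxymethyl}-5-henicosyl-1H-pyrrole-1-carboxylate | CCCCCCCCCCCCCCCCCCCCCc1ccc(CO[Si](C)(C)C(C)(C)C)n1C(=O)OC(C)(C)C | intermediate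
13 | tert-butyl 5-henicosyl-2-(hydroxymethyl)-1H-pyrrole-1-carboxylate | CCCCCCCCCCCCCCCCCCCCCc1ccc(CO)n1C(=O)OC(C)(C)C | intermediate
14 | tert-butyl 2-formyl-5-henicosyl-1H-pyrrole-1-carboxylate | CCCCCCCCCCCCCCCCCCCCCc1ccc(C=O)n1C(=O)OC(C)(C)C | intermediate
15 | 5-henicosyl-1H-pyrrole-2-carbaldehyde | CCCCCCCCCCCCCCCCCCCCCc1ccc(C=O)[nH]1 | target

**Step count and risks**

Total step count: 9. Longest linear sequence: 9 steps (1-docosanol 1 to target 15); Garner aldehyde 6 and diazophosphonate 3 are purchased.

Steps most likely to fail: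

Step 6 (gold cycloisomerisation). The closure may be diverted by attack of the carbamate carbonyl oxygen on the activated alkyne with loss of isobutene, by Meyer–Schuster-type rearrangement of the propargylic alcohol, or by acid-induced loss of the silyl ether from adventitious TfOH. The fallback builds the pyrrole by Paal–Knorr condensation and sets out from docosanal 2. Addition of 2-(1,3-dioxolan-2-yl)ethylmagnesium bromide (from 2-(2-bromoethyl)-1,3-dioxolane and Mg, THF, 0 °C) should give racemic 1-(1,3-dioxolan-2-yl)tetracosan-3-ol F1. Dess–Martin oxidation (CH2Cl2, rt) should give 1-(1,3-dioxolan-2-yl)tetracosan-3-one F2. Heating F2 with NH4OAc in AcOH unmasks the aldehyde and condenses the 1,4-dicarbonyl with ammonia to 2-henicosyl-1H-pyrrole F3. Vilsmeier–Haack formylation (POCl3, DMF, 0 °C → rt, then aq NaOAc) at the free α-position comes back to the route at the target 15.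

Step 3 (acetylide addition). The long-chain lithium acetylide 7 may precipitate at −78 °C, so that addition stalls and the aldehyde is consumed by base-induced side reactions. The fallback makes the C3–C4 bond by acylation, which tolerates 0 °C, and sets out from 1-tricosyne 5. Lithiation as before and reaction with the purchased Weinreb amide tert-butyl (4S)-4-[methoxy(methyl)carbamoyl]-2,2-dimethyl-1,3-oxazolidine-3-carboxylate (CON(C)C(=O)[C@@H]1COC(C)(C)N1C(=O)OC(C)(C)C) in THF at −20 → 0 °C should give the ynone tert-butyl (4S)-2,2-dimethyl-4-(tetracos-2-ynoyl)-1,3-oxazolidine-3-carboxylate F4. Luche reduction (NaBH4, CeCl3·7H2O, MeOH/THF, −20 °C) comes back to the route at 8, as an epimer mixture that serves equally well.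

Step 7 (desilylation). The liberated alkoxide may attack the adjacent N-Boc carbonyl, causing Boc transfer from nitrogen to oxygen or closure to a fused cyclic carbamate with loss of tert-butoxide. The fallback reverses the order of deprotection so that no carbamate is present when the alcohol is freed, and sets out from 12. NaOMe in MeOH/THF at rt should remove the Boc group to give 2-{[tert-butyl(dimethyl)silyl]oxymethyl}-5-henicosyl-1H-pyrrole F5. TBAF in THF at 0 °C should give (5-henicosyl-1H-pyrrol-2-yl)methanol F6, which is oxidised without storage by MnO2 in CH2Cl2 and comes back to the route at the target 15.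

**Further compounds**

F1 | step 6 | 1-(1,3-dioxolan-2-yl)tetracosan-3-ol (racemic) | CCCCCCCCCCCCCCCCCCCCCC(O)CCC1OCCO1
F2 | step 6 | 1-(1,3-dioxolan-2-yl)tetracosan-3-one | CCCCCCCCCCCCCCCCCCCCCC(=O)CCC1OCCO1
F3 | step 6 | 2-henicosyl-1H-pyrrole | CCCCCCCCCCCCCCCCCCCCCc1ccc[nH]1
F4 | step 3 | tert-butyl (4S)-2,2-dimethyl-4-(tetracos-2-ynoyl)-1,3-oxazolidine-3-carboxylate | CCCCCCCCCCCCCCCCCCCCCC#CC(=O)[C@@H]1COC(C)(C)N1C(=O)OC(C)(C)C
F5 | step 7 | 2-{[tert-butyl(dimethyl)silyl]oxymethyl}-5-henicosyl-1H-pyrrole | CCCCCCCCCCCCCCCCCCCCCc1ccc(CO[Si](C)(C)C(C)(C)C)[nH]1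
F6 | step 7 | (5-henicosyl-1H-pyrrol-2-yl)methanol | CCCCCCCCCCCCCCCCCCCCCc1ccc(CO)[nH]1
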